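**Retrosynthetic overview**
- CJ-13,108 is traced back to a terminal alkene (Tsuji–Wacker oxidation gives the side-chain methyl ketone) and to a silyl-protected hydroxy benzoate (lactonisation closes O2–C1).
- The benzene ring C3a–C4–C5–C6–C7–C7a is disconnected by an Alder–Rickert benzannulation (bonds C3a–C4 and C7–C7a, ethylene lost) into an (S)-4-silyloxyalk-2-ynoate and 1,3-dimethoxycyclohexa-1,3-diene.
- The feature the strategy rests on: the phthalide benzene ring carries methoxy groups on C5 and C7, the carboxyl carbon C1 on C7a and the carbinol carbon C3 on C3a. This is a 2,4-dimethoxy-6-alkylbenzoate, exactly the pattern this diene/ynoate pair delivers.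
- The ynoate comes from asymmetric zinc alkynylation of pentadec-14-enal with methyl propiolate (sets C3); the enal from 12-bromododecan-1-ol and allylmagnesium bromide; the diene from 1,3-dimethoxybenzene by Birch reduction and conjugation.
- Ring order: benzene ring first (step 7), γ-lactone ring second (step 8).

Key step: step 7

Assumption: the (R,R)-ProPhenol–zinc catalyst is taken to deliver the alkynyl group to the Re face of an unbranched aliphatic aldehyde, which gives the (S)-carbinol; the configuration of 8 is to be checked by Mosher ester analysis, and the (S,S)-ligand is used instead should the sense be the opposite.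

**Route**

Step 1
Reactants: 1 12-bromododecan-1-ol; 2 allylmagnesium bromide
Product: 4 pentadec-14-en-1-ol, via bromomagnesium 12-bromododecan-1-olate 3 (not isolated)
Conditions: 2 (2.5 equiv), Li2CuCl4 (3 mol %), THF, 0 °C to rt; aq. NH4Cl
Reagents that add atoms: none
Why: The first equivalent of the Grignard reagent masks the hydroxyl as its magnesium alkoxide and the second should couple with the primary bromide under copper catalysis (Kochi cross-coupling), which is routine for ω-bromoalkanols.

Step 2
Reactants: 4 pentadec-14-en-1-ol
Product: 5 pentadec-14-enal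
Conditions: TEMPO (10 mol %), PhI(OAc)2 (1.1 equiv), CH2Cl2, rt
Reagents that add atoms: none
Why: The oxoammonium-mediated oxidation of a primary alcohol should stop at the aldehyde and leave the isolated terminal alkene untouched.

Step 3
Reactants: 5 pentadec-14-enal; 6 methyl propiolate
Product: 8 methyl (S)-4-hydroxyoctadec-17-en-2-ynoate, via methyl 3-(methylzincio)prop-2-ynoate 7 (not isolated)
Conditions: (R,R)-ProPhenol (20 mol %), Ph3P=O (40 mol %), Me2Zn (3 equiv), 6 (3 equiv), toluene, 4 °C, slow addition of 5; aq. NH4Cl
Reagents that add atoms: none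
Why: In this catalytic asymmetric alkynylation the dinuclear zinc–ProPhenol complex holds the aldehyde on one zinc and the alkynyl group on the other and should deliver the alkynyl group to the Re face of the aldehyde, which sets the (S)-carbinol centre (the later C3).

Step 4
Reactants: 8 methyl (S)-4-hydroxyoctadec-17-en-2-ynoate
Product: 9 methyl (S)-4-(tert-butyldimethylsilyloxy)octadec-17-en-2-ynoate
Conditions: TBSOTf (1.2 equiv), 2,6-lutidine (1.5 equiv), CH2Cl2, −78 to 0 °C
Reagents that add atoms: tert-butyldimethylsilyl triflate, CC(C)(C)[Si](C)(C)OS(=O)(=O)C(F)(F)F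
Why: O-Silylation with a silyl triflate and a hindered, non-nucleophilic base at low temperature should protect the carbinol without base-induced isomerisation of the γ-hydroxy ynoate or conjugate addition to it, and it does not touch the stereocentre.

Step 5
Reactants: 10 1,3-dimethoxybenzene
Product: 11 1,5-dimethoxycyclohexa-1,4-diene
Conditions: Na (2.5 equiv), liq. NH3, EtOH, Et2O, −78 to −33 °C; H2O, pentane (no acid)
Reagents that add atoms: none
Why: Birch reduction of an arene with two donor groups protonates the carbons that bear no oxygen, so both methoxy groups should remain on the double bonds of the 1,4-diene.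

Step 6
Reactants: 11 1,5-dimethoxycyclohexa-1,4-diene
Product: 12 1,3-dimethoxycyclohexa-1,3-diene
Conditions: KOt-Bu (10 mol %), DMSO, rt; pentane/H2O; distilled and stored over K2CO3
Reagents that add atoms: none
Why: Base-mediated prototropic isomerisation (deprotonation of the CH2 between the two methoxy-bearing carbons, reprotonation at a terminus of the pentadienyl anion) should give an equilibrium mixture rich in the conjugated diene, which is used as such because residual 11 is not a diene partner.

Step 7
Reactants: 9 methyl (S)-4-(tert-butyldimethylsilyloxy)octadec-17-en-2-ynoate; 12 1,3-dimethoxycyclohexa-1,3-diene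
Product: 14 methyl (S)-2-[1-(tert-butyldimethylsilyloxy)pentadec-14-enyl]-4,6-dimethoxybenzoate, via bicyclo[2.2.2]octadiene adduct 13 (not isolated)
Conditions: 12 (4 equiv), neat, BHT (cat.), base-washed sealed tube, 180 °C
Reagents that add atoms: none
Why: Heating the electron-rich 1,3-dialkoxydiene 12 with the electron-poor ynoate 9 without catalyst should bring about a concerted, asynchronous [4+2] cycloaddition that forms C3a–C4 and C7–C7a (phthalide numbering) and gives the bicyclo[2.2.2]octa-2,5-diene 13, which at the same temperature expels its ethano bridge as ethylene in a retro-Diels–Alder step driven by aromatisation and loss of a gas. The closest known reaction type is the Alder–Rickert synthesis of 6-substituted 2,4-dimethoxybenzoates from 1,3-dimethoxycyclohexadienes and alk-2-ynoates. The benzene ring is thus closed by an intermolecular cycloaddition that makes two σ bonds at once and is unveiled by cycloreversion, not by cyclisation of a chain. No new stereocentre remains, since the two bridgehead centres of 13 vanish on aromatisation, and the (S)-carbinol carbon, a silyl-protected spectator in a neutral, base-free melt, should keep its configuration. The step needs regioselectivity, which the diene secures: its unsubstituted terminus C4, made nucleophilic by both methoxy groups, bonds to the β-carbon of the ynoate (the future C3a), so that the ester carbon ends up next to the methoxy-bearing former bridgehead (C7). It also needs chemoselectivity, and the isolated terminal alkene, an unactivated dienophile, should not compete with the ynoate.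

Step 8
Reactants: 14 methyl (S)-2-[1-(tert-butyldimethylsilyloxy)pentadec-14-enyl]-4,6-dimethoxybenzoate
Product: 16 (S)-5,7-dimethoxy-3-(tetradec-13-enyl)isobenzofuran-1(3H)-one, via hydroxy ester 15 (not isolated)
Conditions: Bu4NF (1.5 equiv), THF, 0 °C to rt; aq. NH4Cl
Reagents that add atoms: none
Why: Fluoride desilylation frees the benzylic oxygen, which should close the five-membered lactone onto the ortho ester at once (intramolecular transesterification); the C3–O bond is never broken, so the configuration is retained.

Step 9
Reactants: 16 (S)-5,7-dimethoxy-3-(tetradec-13-enyl)isobenzofuran-1(3H)-one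
Product: 17 CJ-13,108, (S)-5,7-dimethoxy-3-(13-oxotetradecyl)isobenzofuran-1(3H)-one
Conditions: PdCl2 (10 mol %), CuCl (1 equiv), O2 (1 atm), DMF/H2O (7:1), rt
Reagents that add atoms: water, O
Why: In the Tsuji–Wacker oxidation divalent palladium activates the terminal alkene for Markovnikov attack of water to give the methyl ketone, and the zerovalent palladium formed is reoxidised by CuCl and O2; the lactone, the aryl ethers and the remote stereocentre are not affected.

**Compound list**

1 | 12-bromododecan-1-ol | OCCCCCCCCCCCCBr | starting material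
2 | allylmagnesium bromide | C=CC[Mg]Br | starting material
3 | bromomagnesium 12-bromododecan-1-olate | BrCCCCCCCCCCCCO[Mg]Br | intermediate (not isolated)
4 | pentadec-14-en-1-ol | OCCCCCCCCCCCCCC=C | intermediate
5 | pentadec-14-enal | O=CCCCCCCCCCCCCC=C | intermediate
6 | methyl propiolate | C#CC(=O)OC | starting material
7 | methyl 3-(methylzincio)prop-2-ynoate | COC(=O)C#C[Zn]C | intermediate (not isolated)
8 | methyl (S)-4-hydroxyoctadec-17-en-2-ynoate | COC(=O)C#C[C@H](CCCCCCCCCCCCC=C)O | intermediate
9 | methyl (S)-4-(tert-butyldimethylsilyloxy)octadec-17-en-2-ynoate | COC(=O)C#C[C@H](CCCCCCCCCCCCC=C)O[Si](C)(C)C(C)(C)C | intermediate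
10 | 1,3-dimethoxybenzene | COc1cccc(OC)c1 | starting material
11 | 1,5-dimethoxycyclohexa-1,4-diene | COC1=CCC=C(OC)C1 | intermediate
12 | 1,3-dimethoxycyclohexa-1,3-diene | COC1=CC(OC)=CCC1 | intermediate
13 | methyl 3-[(S)-1-(tert-butyldimethylsilyloxy)pentadec-14-enyl]-1,5-dimethoxybicyclo[2.2.2]octa-2,5-diene-2-carboxylate (both bridgehead diastereomers) | COC(=O)C1=C([C@H](CCCCCCCCCCCCC=C)O[Si](C)(C)C(C)(C)C)C2CCC1(OC)C=C2OC | intermediate (not isolated)
14 | methyl (S)-2-[1-(tert-butyldimethylsilyloxy)pentadec-14-enyl]-4,6-dimethoxybenzoate | COC(=O)c1c(OC)cc(OC)cc1[C@H](CCCCCCCCCCCCC=C)O[Si](C)(C)C(C)(C)C | intermediate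
15 | methyl (S)-2-(1-hydroxypentadec-14-enyl)-4,6-dimethoxybenzoate (present as its alkoxide) | COC(=O)c1c(OC)cc(OC)cc1[C@H](CCCCCCCCCCCCC=C)O | intermediate (not isolated)
16 | (S)-5,7-dimethoxy-3-(tetradec-13-enyl)isobenzofuran-1(3H)-one | COc1cc(OC)c2c(c1)[C@H](CCCCCCCCCCCCC=C)OC2=O | intermediate
17 | CJ-13,108, (S)-5,7-dimethoxy-3-(13-oxotetradecyl)isobenzofuran-1(3H)-one | COc1cc(OC)c2c(c1)[C@H](CCCCCCCCCCCCC(C)=O)OC2=O | target

**Step count**

Total: 9 steps. Longest linear sequence: 7 steps (steps 1, 2, 3, 4, 7, 8, 9, from 12-bromododecan-1-ol); the diene arm (steps 5 and 6) is two steps.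

**Steps most likely to fail**

Step 7. The hindered γ-silyloxy ynoate may add so slowly at 180 °C that thermal dimerisation and aromatisation of the diene, or prototropic isomerisation of the ynoate to an allene, outrun the cycloaddition. The fallback sets out from 9 and comes back at 14; it uses a more electron-rich diene whose bridge is lost more easily. Commercial dimedone is bis-silylated (TMSOTf, Et3N, Et2O, 0 °C) to 5,5-dimethyl-1,3-bis(trimethylsilyloxy)cyclohexa-1,3-diene F1. Heating F1 with 9 in toluene at about 140 °C should give the bicyclo[2.2.2]octadiene adduct methyl 3-[(S)-1-(tert-butyldimethylsilyloxy)pentadec-14-enyl]-8,8-dimethyl-1,5-bis(trimethylsilyloxy)bicyclo[2.2.2]octa-2,5-diene-2-carboxylate F2 (not isolated), which loses isobutene to give methyl (S)-2-[1-(tert-butyldimethylsilyloxy)pentadec-14-enyl]-4,6-bis(trimethylsilyloxy)benzoate F3. K2CO3 (cat.) in MeOH at 0 °C should cleave only the two aryl trimethylsilyl ethers to methyl (S)-2-[1-(tert-butyldimethylsilyloxy)pentadec-14-enyl]-4,6-dihydroxybenzoate F4, and MeI with K2CO3 in acetone at reflux methylates both phenols to 14.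

Step 3. Facial selectivity may be poor with the unbranched aldehyde, and self-aldol condensation of 5 under the zinc alkoxide conditions may consume it. The fallback sets out from 5 and comes back at 9; it sets the centre by ketone reduction instead of by addition. Lithium (trimethylsilyl)acetylide (THF, −78 °C) adds to 5 to give racemic 1-(trimethylsilyl)heptadec-16-en-1-yn-3-ol F5, and Dess–Martin periodinane oxidises it to 1-(trimethylsilyl)heptadec-16-en-1-yn-3-one F6. Noyori transfer hydrogenation with RuCl[(S,S)-TsDPEN](p-cymene) in i-PrOH should give (S)-1-(trimethylsilyl)heptadec-16-en-1-yn-3-ol F7. TBSOTf with 2,6-lutidine gives the silyl ether (S)-tert-butyldimethyl{[1-(trimethylsilyl)heptadec-16-en-1-yn-3-yl]oxy}silane F8, and K2CO3 in MeOH removes the alkynyl silyl group to give (S)-tert-butyl(heptadec-16-en-1-yn-3-yloxy)dimethylsilane F9. Deprotonation of F9 with n-BuLi (THF, −78 °C) and trapping with methyl chloroformate gives 9.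

Step 9. Palladium hydride-mediated migration of the terminal double bond along the chain before oxidation would lead to regioisomeric ketones, and anti-Markovnikov attack of water would give some aldehyde. The fallback sets out from 16 and comes back at 17; it hydrates the alkene by a radical path and then oxidises. Mukaiyama hydration (Co(acac)2 cat., PhSiH3, O2, i-PrOH/THF, rt) should give (3S)-3-(13-hydroxytetradecyl)-5,7-dimethoxyisobenzofuran-1(3H)-one F10 as both epimers at the side-chain carbinol (any ketone formed directly is already the target), and Dess–Martin periodinane in CH2Cl2 oxidises F10 to 17.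

**Further compounds**

F1 | step 7 | 5,5-dimethyl-1,3-bis(trimethylsilyloxy)cyclohexa-1,3-diene | C[Si](C)(C)OC1=CC(O[Si](C)(C)C)=CC(C)(C)C1
F2 | step 7 | methyl 3-[(S)-1-(tert-butyldimethylsilyloxy)pentadec-14-enyl]-8,8-dimethyl-1,5-bis(trimethylsilyloxy)bicyclo[2.2.2]octa-2,5-diene-2-carboxylate | COC(=O)C1=C([C@H](CCCCCCCCCCCCC=C)O[Si](C)(C)C(C)(C)C)C2C(C)(C)CC1(O[Si](C)(C)C)C=C2O[Si](C)(C)C
F3 | step 7 | methyl (S)-2-[1-(tert-butyldimethylsilyloxy)pentadec-14-enyl]-4,6-bis(trimethylsilyloxy)benzoate | COC(=O)c1c(O[Si](C)(C)C)cc(O[Si](C)(C)C)cc1[C@H](CCCCCCCCCCCCC=C)O[Si](C)(C)C(C)(C)C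
F4 | step 7 | methyl (S)-2-[1-(tert-butyldimethylsilyloxy)pentadec-14-enyl]-4,6-dihydroxybenzoate | COC(=O)c1c(O)cc(O)cc1[C@H](CCCCCCCCCCCCC=C)O[Si](C)(C)C(C)(C)C
F5 | step 3 | racemic 1-(trimethylsilyl)heptadec-16-en-1-yn-3-ol | C[Si](C)(C)C#CC(O)CCCCCCCCCCCCC=C
F6 | step 3 | 1-(trimethylsilyl)heptadec-16-en-1-yn-3-one | C[Si](C)(C)C#CC(=O)CCCCCCCCCCCCC=C
F7 | step 3 | (S)-1-(trimethylsilyl)heptadec-16-en-1-yn-3-ol | C[Si](C)(C)C#C[C@H](CCCCCCCCCCCCC=C)O
F8 | step 3 | (S)-tert-butyldimethyl{[1-(trimethylsilyl)heptadec-16-en-1-yn-3-yl]oxy}silane | C[Si](C)(C)C#C[C@H](CCCCCCCCCCCCC=C)O[Si](C)(C)C(C)(C)C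
F9 | step 3 | (S)-tert-butyl(heptadec-16-en-1-yn-3-yloxy)dimethylsilane | C#C[C@H](CCCCCCCCCCCCC=C)O[Si](C)(C)C(C)(C)C
F10 | step 9 | (3S)-3-(13-hydroxytetradecyl)-5,7-dimethoxyisobenzofuran-1(3H)-one (both side-chain epimers) | COc1cc(OC)c2c(c1)[C@H](CCCCCCCCCCCCC(C)O)OC2=O
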